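**Strategy.** Everything rests on making the benzylic O1–C2 bond of the tetrahydrofuran, with the C3 stereocentre beside it, by ring expansion of an all-cis 2-aryl-3-(silyloxymethyl)cyclopropanecarbaldehyde. A Lewis acid breaks the cyclopropane bond between the aryl-bearing and formyl-bearing carbons while the formyl oxygen closes on the benzylic carbon. This single operation forms the oxygen ring, sets C2 trans to an untouched C3 and leaves a 2,3-dihydrofuran whose enol ether is nucleophilic at C4, the site still lacking the aroyl group. The cyclopropane comes from an enantioselective intramolecular cyclopropanation of a (Z)-cinnamyl diazoacetate, and one aryl bromide supplies both arenes.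

Key step: step 10

**Remarks**
- Numbering: furan-type rings are numbered O1, C2 (aryl), C3 (CH2O), C4, C5 as in the target. Cyclopropanes are numbered C1 (carbonyl-bearing), C2 (aryl), C3 (CH2O). Ar = 3-(tert-butyldimethylsilyloxy)-4-methoxyphenyl, TBS = tert-butyldimethylsilyl, TBDPS = tert-butyldiphenylsilyl.
- Assumption: the MEPY catalysts are taken to show the facial sense known for allyl and (Z)-allylic diazoacetates, where the (5S) catalyst gives (1R,5S) lactones; the (1S,5R,6S) lactone needed here is therefore assigned to Rh2(5R-MEPY)4, and the antipodal catalyst is available should the sense prove opposite.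
- Protecting groups: both phenols are carried as TBS ethers and the primary alcohol as a TBDPS ether. The TBDPS group is robust to Sc(OTf)3 and to the chloroiminium reagent of step 11 and keeps its oxygen non-nucleophilic in the key step. The aryl TBS ethers fall in the base equilibration of step 14, so no hydrogenolysis is needed near the aryl ketone and the benzylic ring C–O bond.
- The aroyl group is installed at C4 by formylation, aryllithium addition and oxidation, each a documented reaction of cyclic enol ethers.

**Route**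

Step 1
Reactants: 1 5-bromo-2-methoxyphenol
Product: 2 tert-butyl(5-bromo-2-methoxyphenoxy)dimethylsilane
Conditions: TBSCl, imidazole, DMF, rt
Reagents that add atoms: tert-butyldimethylsilyl chloride, CC(C)(C)[Si](C)(C)Cl
Why: Imidazole-promoted silylation of a phenol is routine, and the aryl TBS ether should withstand the amine bases, organometallics and Lewis acids used up to step 14, where it is removed on purpose.

Step 2
Reactants: 2 tert-butyl(5-bromo-2-methoxyphenoxy)dimethylsilane; 3 propargyl alcohol
Product: 4 3-[3-(tert-butyldimethylsilyloxy)-4-methoxyphenyl]prop-2-yn-1-ol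
Conditions: PdCl2(PPh3)2 (5 mol %), CuI (5 mol %), Et3N, DMF, 70 °C
Reagents that add atoms: none
Why: Sonogashira coupling should join the aryl bromide to the terminal alkyne through oxidative addition to zerovalent palladium and transmetalation from the copper acetylide, with neither the free hydroxyl nor the aryl silyl ether interfering.

Step 3
Reactants: 4 3-[3-(tert-butyldimethylsilyloxy)-4-methoxyphenyl]prop-2-yn-1-ol
Product: 5 (Z)-3-[3-(tert-butyldimethylsilyloxy)-4-methoxyphenyl]prop-2-en-1-ol
Conditions: H2 (1 atm), Pd/CaCO3 poisoned with Pb(OAc)2 (Lindlar catalyst), quinoline, EtOAc, rt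
Reagents that add atoms: none
Why: Lindlar semihydrogenation delivers both hydrogens to one face of the alkyne on the poisoned palladium surface and should stop at the (Z)-alkene, the geometry that later places aryl and CH2O cis on the cyclopropane.

Step 4
Reactants: 5 (Z)-3-[3-(tert-butyldimethylsilyloxy)-4-methoxyphenyl]prop-2-en-1-ol; 6 bromoacetyl bromide
Product: 7 (Z)-3-Ar-prop-2-en-1-yl bromoacetate
Conditions: NaHCO3, MeCN, 0 °C
Reagents that add atoms: none
Why: Acylation of the primary allylic alcohol by the acyl bromide under bicarbonate buffering should be fast at 0 °C and leave the electron-rich (Z)-cinnamyl system unionised.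

Step 5
Reactants: 7 (Z)-3-Ar-prop-2-en-1-yl bromoacetate
Product: 10 (Z)-3-Ar-prop-2-en-1-yl diazoacetate, via ditosylhydrazide 8 (not isolated), via tosylhydrazone 9 (not isolated)
Conditions: TsNHNHTs, DBU, THF, 0 °C
Reagents that add atoms: N,N'-ditosylhydrazine, Cc1ccc(cc1)S(=O)(=O)NNS(=O)(=O)c1ccc(C)cc1
Why: In this ditosylhydrazine route to diazoacetates the hydrazide anion should displace bromide to give 8, DBU should expel one sulfinate to give 9, and a Bamford–Stevens-type loss of the second sulfinate should give the diazo ester at 0 °C without touching the alkene.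

Step 6
Reactants: 10 (Z)-3-Ar-prop-2-en-1-yl diazoacetate
Product: 11 (1S,5R,6S)-6-Ar-3-oxabicyclo[3.1.0]hexan-2-one (aryl endo)
Conditions: Rh2(5R-MEPY)4 [dirhodium tetrakis(methyl (5R)-2-oxopyrrolidine-5-carboxylate)] (1 mol %), CH2Cl2, reflux, slow addition of 10
Reagents that add atoms: none
Why: Enantioselective intramolecular cyclopropanation by the rhodium carbene formed on the chiral dirhodium carboxamidate (divalent rhodium) adds to the alkene with retention of its (Z)-geometry, so the aryl group should lie cis to the fused lactone and the three new centres be all-cis, while the pyrrolidone ester ligands select the alkene face and thereby the 1S,5R,6S configuration.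

Step 7
Reactants: 11 (1S,5R,6S)-6-Ar-3-oxabicyclo[3.1.0]hexan-2-one
Product: 12 (1S,2S,3R)-2-Ar-3-(hydroxymethyl)-N-methoxy-N-methylcyclopropane-1-carboxamide (all-cis)
Conditions: MeNH(OMe)·HCl, AlMe3, CH2Cl2, 0 °C to rt; aq. potassium sodium tartrate
Reagents that add atoms: N,O-dimethylhydroxylamine hydrochloride, CNOC.Cl
Why: Weinreb aminolysis with the aluminium amide opens the lactone at its acyl carbon, so no stereocentre is touched and the carbonyl arrives at an oxidation level that can be stopped at the aldehyde.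

Step 8
Reactants: 12 (1S,2S,3R)-2-Ar-3-(hydroxymethyl)-N-methoxy-N-methylcyclopropane-1-carboxamide
Product: 13 (1S,2S,3R)-2-Ar-3-[(tert-butyldiphenylsilyloxy)methyl]-N-methoxy-N-methylcyclopropane-1-carboxamide
Conditions: TBDPSCl, imidazole, DMF, rt (crude 12 used at once)
Reagents that add atoms: tert-butyl(chloro)diphenylsilane, CC(C)(C)[Si](Cl)(c1ccccc1)c1ccccc1
Why: Silylation of the primary alcohol directly on the crude hydroxy amide should forestall relactonisation, and it installs the bulky, acid-robust group that the key step and step 11 require.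

Step 9
Reactants: 13 (1S,2S,3R)-2-Ar-3-[(tert-butyldiphenylsilyloxy)methyl]-N-methoxy-N-methylcyclopropane-1-carboxamide
Product: 15 (1S,2S,3R)-2-Ar-3-[(tert-butyldiphenylsilyloxy)methyl]cyclopropane-1-carbaldehyde (all-cis), via aluminium hemiaminal 14 (not isolated)
Conditions: i-Bu2AlH, THF, −78 °C; aq. potassium sodium tartrate
Reagents that add atoms: none
Why: Hydride reduction of a Weinreb amide with i-Bu2AlH should halt at the chelated hemiaminal 14, which releases the aldehyde only on work-up, and any epimerisation at C1 would be harmless because that carbon becomes trigonal in step 10.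

Step 10
Reactants: 15 (1S,2S,3R)-2-Ar-3-[(tert-butyldiphenylsilyloxy)methyl]cyclopropane-1-carbaldehyde
Product: 16 (2S,3R)-2-Ar-3-[(tert-butyldiphenylsilyloxy)methyl]-2,3-dihydrofuran (2,3-trans)
Conditions: Sc(OTf)3 (10 mol %), 4 Å molecular sieves, CH2Cl2 (0.02 M), slow addition of 15, 0 °C to rt; Et3N quench, Et3N-deactivated silica
Reagents that add atoms: none
Why: Sc(OTf)3 (trivalent scandium) should bind the formyl oxygen and polarise the cyclopropane C1–C2 bond (formyl-bearing to aryl-bearing carbon) until it breaks heterolytically, giving a contact ion pair of a para-methoxy-stabilised benzylic cation and a scandium enolate whose oxygen then bonds to the benzylic carbon, in effect a 1,3-shift of that carbon from carbon to oxygen. The closest known reaction is the acid-promoted Cloke–Wilson rearrangement of aryl-substituted cyclopropyl aldehydes and ketones to 2,3-dihydrofurans. The one ring formed, the dihydrofuran, closes by O-alkylation of the enolate in a 5-(enolendo) mode onto a trigonal or ion-paired benzylic carbon, so no in-line trajectory through the old ring is demanded. The one new stereocentre, C2, is controlled by the retained C3 centre: oxygen should enter opposite the departing carbon (inversion of the all-cis cyclopropane), a freer cation should still place the aryl group anti to the CH2OTBDPS group, and because the C2–O1 bond can re-ionise under the catalyst the 2,3-trans isomer is also the one expected at equilibrium. The step needs O-closure to outrun proton loss from C3, hydride shift and bimolecular attack of product enol ether or a second aldehyde on the activated substrate, which the para-methoxy donor, the single cis-placed formyl acceptor, high dilution with slow addition and the non-nucleophilic silyl ethers are meant to secure. C3 is never trigonal, so the enantiomeric purity set in step 6 should be carried through.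

Step 11
Reactants: 16 (2S,3R)-2-Ar-3-[(tert-butyldiphenylsilyloxy)methyl]-2,3-dihydrofuran
Product: 18 (2S,3R)-2-Ar-3-[(tert-butyldiphenylsilyloxy)methyl]-2,3-dihydrofuran-4-carbaldehyde, via iminium chloride 17 (not isolated)
Conditions: POCl3, DMF, 0 °C to rt; aq. NaOAc, 0 °C
Reagents that add atoms: N,N-dimethylformamide, CN(C)C=O; water, O
Why: Vilsmeier–Haack formylation should attack the enol ether at its nucleophilic carbon C4, as it does with glycals and simple cyclic enol ethers, and buffered hydrolysis of iminium 17 should give the vinylogous formate without disturbing C2 or C3.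

Step 12
Reactants: 18 (2S,3R)-2-Ar-3-[(tert-butyldiphenylsilyloxy)methyl]-2,3-dihydrofuran-4-carbaldehyde; 2 tert-butyl(5-bromo-2-methoxyphenoxy)dimethylsilane
Product: 20 [(2S,3R)-2-Ar-3-[(tert-butyldiphenylsilyloxy)methyl]-2,3-dihydrofuran-4-yl](Ar)methanol (both carbinol epimers), via aryllithium 19 (not isolated)
Conditions: 2, n-BuLi, THF, −78 °C; then 18, −78 °C; H2O
Reagents that add atoms: none
Why: Bromine–lithium exchange on 2 should give aryllithium 19, which adds 1,2 to the aldehyde of the vinylogous formate at −78 °C, and the new carbinol centre forms as an epimer mixture that the next step erases.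

Step 13
Reactants: 20 [(2S,3R)-2-Ar-3-[(tert-butyldiphenylsilyloxy)methyl]-2,3-dihydrofuran-4-yl](Ar)methanol
Product: 21 [(2S,3R)-2-Ar-3-[(tert-butyldiphenylsilyloxy)methyl]-2,3-dihydrofuran-4-yl](Ar)methanone
Conditions: MnO2, CH2Cl2, rt (crude 20)
Reagents that add atoms: none
Why: MnO2 oxidation of the doubly activated alcohol (benzylic and allylic) runs under neutral conditions, which should avoid acid-induced ionisation of the carbinol and give the vinylogous ester.

Step 14
Reactants: 21 [(2S,3R)-2-Ar-3-[(tert-butyldiphenylsilyloxy)methyl]-2,3-dihydrofuran-4-yl](Ar)methanone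
Product: 24 [(2S,3R,4S)-2-(3-hydroxy-4-methoxyphenyl)-3-[(tert-butyldiphenylsilyloxy)methyl]tetrahydrofuran-4-yl](3-hydroxy-4-methoxyphenyl)methanone (all-trans), via lithium enolate 22 (not isolated), via cis ketone 23 (not isolated)
Conditions: LiBH(s-Bu)3, THF, −78 °C; then MeOH, K2CO3, −78 °C to rt
Reagents that add atoms: none
Why: LiBH(s-Bu)3 should reduce the vinylogous ester by conjugate (1,4) hydride addition at the unhindered C5, as it does with dihydropyranones, protonation of enolate 22 by methanol should give mainly the 3,4-cis ketone 23, and methanolic K2CO3 should then equilibrate C4 through the enolate to the thermodynamically preferred all-trans arrangement (4S, aroyl trans to CH2O) while cleaving both aryl TBS ethers by methanolysis and leaving the alkyl TBDPS ether intact.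

Step 15
Reactants: 24 [(2S,3R,4S)-2-(3-hydroxy-4-methoxyphenyl)-3-[(tert-butyldiphenylsilyloxy)methyl]tetrahydrofuran-4-yl](3-hydroxy-4-methoxyphenyl)methanone
Product: 25 [(2S,3R,4S)-2-(3-hydroxy-4-methoxyphenyl)-3-(hydroxymethyl)tetrahydrofuran-4-yl](3-hydroxy-4-methoxyphenyl)methanone (target; 3S,4R,5S in oxolan-3-yl numbering)
Conditions: Bu4NF, AcOH, THF, rt
Reagents that add atoms: none
Why: Fluoride should cleave the primary TBDPS ether, and the acetic acid buffer keeps the medium from becoming basic enough to disturb C4 or open the ring, so the target is released with all three stereocentres in place.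

**Compound list**

1 | 5-bromo-2-methoxyphenol | COc1ccc(Br)cc1O | starting material
2 | tert-butyl(5-bromo-2-methoxyphenoxy)dimethylsilane | COc1ccc(Br)cc1O[Si](C)(C)C(C)(C)C | intermediate
3 | propargyl alcohol (prop-2-yn-1-ol) | C#CCO | starting material
4 | 3-[3-(tert-butyldimethylsilyloxy)-4-methoxyphenyl]prop-2-yn-1-ol | COc1ccc(C#CCO)cc1O[Si](C)(C)C(C)(C)C | intermediate
5 | (Z)-3-[3-(tert-butyldimethylsilyloxy)-4-methoxyphenyl]prop-2-en-1-ol | COc1ccc(/C=C\CO)cc1O[Si](C)(C)C(C)(C)C | intermediate
6 | bromoacetyl bromide | O=C(Br)CBr | starting material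
7 | (Z)-3-Ar-prop-2-en-1-yl bromoacetate | COc1ccc(/C=C\COC(=O)CBr)cc1O[Si](C)(C)C(C)(C)C | intermediate
8 | (Z)-3-Ar-prop-2-en-1-yl 2-[1,2-bis(p-tolylsulfonyl)hydrazin-1-yl]acetate | COc1ccc(/C=C\COC(=O)CN(NS(=O)(=O)c2ccc(C)cc2)S(=O)(=O)c2ccc(C)cc2)cc1O[Si](C)(C)C(C)(C)C | intermediate (not isolated)
9 | (Z)-3-Ar-prop-2-en-1-yl 2-(p-tolylsulfonylhydrazono)acetate | COc1ccc(/C=C\COC(=O)C=NNS(=O)(=O)c2ccc(C)cc2)cc1O[Si](C)(C)C(C)(C)C | intermediate (not isolated)
10 | (Z)-3-Ar-prop-2-en-1-yl diazoacetate | COc1ccc(/C=C\COC(=O)C=[N+]=[N-])cc1O[Si](C)(C)C(C)(C)C | intermediate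
11 | (1S,5R,6S)-6-Ar-3-oxabicyclo[3.1.0]hexan-2-one | O=C1OC[C@@H]2[C@H](c3ccc(OC)c(O[Si](C)(C)C(C)(C)C)c3)[C@H]12 | intermediate
12 | (1S,2S,3R)-2-Ar-3-(hydroxymethyl)-N-methoxy-N-methylcyclopropane-1-carboxamide | CON(C)C(=O)[C@@H]1[C@H](CO)[C@@H]1c1ccc(OC)c(O[Si](C)(C)C(C)(C)C)c1 | intermediate
13 | (1S,2S,3R)-2-Ar-3-[(tert-butyldiphenylsilyloxy)methyl]-N-methoxy-N-methylcyclopropane-1-carboxamide | CON(C)C(=O)[C@@H]1[C@H](CO[Si](c2ccccc2)(c2ccccc2)C(C)(C)C)[C@@H]1c1ccc(OC)c(O[Si](C)(C)C(C)(C)C)c1 | intermediate
14 | diisobutylaluminium hemiaminal of 13 (O–Al(i-Bu)2 adduct at the amide carbon) | CON(C)C(O[Al](CC(C)C)CC(C)C)[C@@H]1[C@H](CO[Si](c2ccccc2)(c2ccccc2)C(C)(C)C)[C@@H]1c1ccc(OC)c(O[Si](C)(C)C(C)(C)C)c1 | intermediate (not isolated)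
15 | (1S,2S,3R)-2-Ar-3-[(tert-butyldiphenylsilyloxy)methyl]cyclopropane-1-carbaldehyde (all-cis; key-step precursor) | O=C[C@@H]1[C@H](CO[Si](c2ccccc2)(c2ccccc2)C(C)(C)C)[C@@H]1c1ccc(OC)c(O[Si](C)(C)C(C)(C)C)c1 | intermediate
16 | (2S,3R)-2-Ar-3-[(tert-butyldiphenylsilyloxy)methyl]-2,3-dihydrofuran (2,3-trans; key-step product) | O1[C@H](c2ccc(OC)c(O[Si](C)(C)C(C)(C)C)c2)[C@@H](CO[Si](c2ccccc2)(c2ccccc2)C(C)(C)C)C=C1 | intermediate
17 | N,N-dimethyliminium chloride of aldehyde 18 | O1[C@H](c2ccc(OC)c(O[Si](C)(C)C(C)(C)C)c2)[C@@H](CO[Si](c2ccccc2)(c2ccccc2)C(C)(C)C)C(C=[N+](C)C)=C1.[Cl-] | intermediate (not isolated)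
18 | (2S,3R)-2-Ar-3-[(tert-butyldiphenylsilyloxy)methyl]-2,3-dihydrofuran-4-carbaldehyde | O1[C@H](c2ccc(OC)c(O[Si](C)(C)C(C)(C)C)c2)[C@@H](CO[Si](c2ccccc2)(c2ccccc2)C(C)(C)C)C(C=O)=C1 | intermediate
19 | [3-(tert-butyldimethylsilyloxy)-4-methoxyphenyl]lithium | [Li]c1ccc(OC)c(O[Si](C)(C)C(C)(C)C)c1 | intermediate (not isolated)
20 | [(2S,3R)-2-Ar-3-[(tert-butyldiphenylsilyloxy)methyl]-2,3-dihydrofuran-4-yl](Ar)methanol, both carbinol epimers | O1[C@H](c2ccc(OC)c(O[Si](C)(C)C(C)(C)C)c2)[C@@H](CO[Si](c2ccccc2)(c2ccccc2)C(C)(C)C)C(C(O)c2ccc(OC)c(O[Si](C)(C)C(C)(C)C)c2)=C1 | intermediate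
21 | [(2S,3R)-2-Ar-3-[(tert-butyldiphenylsilyloxy)methyl]-2,3-dihydrofuran-4-yl](Ar)methanone | O1[C@H](c2ccc(OC)c(O[Si](C)(C)C(C)(C)C)c2)[C@@H](CO[Si](c2ccccc2)(c2ccccc2)C(C)(C)C)C(C(=O)c2ccc(OC)c(O[Si](C)(C)C(C)(C)C)c2)=C1 | intermediate
22 | lithium enolate of ketone 23 (exocyclic at C4) | O1[C@H](c2ccc(OC)c(O[Si](C)(C)C(C)(C)C)c2)[C@@H](CO[Si](c2ccccc2)(c2ccccc2)C(C)(C)C)C(=C([O-])c2ccc(OC)c(O[Si](C)(C)C(C)(C)C)c2)C1.[Li+] | intermediate (not isolated)
23 | [(2S,3R,4R)-2-Ar-3-[(tert-butyldiphenylsilyloxy)methyl]tetrahydrofuran-4-yl](Ar)methanone (3,4-cis) | COc1ccc(C(=O)[C@H]2CO[C@H](c3ccc(OC)c(O[Si](C)(C)C(C)(C)C)c3)[C@H]2CO[Si](c4ccccc4)(c5ccccc5)C(C)(C)C)cc1O[Si](C)(C)C(C)(C)C | intermediate (not isolated)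
24 | [(2S,3R,4S)-2-(3-hydroxy-4-methoxyphenyl)-3-[(tert-butyldiphenylsilyloxy)methyl]tetrahydrofuran-4-yl](3-hydroxy-4-methoxyphenyl)methanone (all-trans) | COc1ccc(C(=O)[C@@H]2CO[C@H](c3ccc(OC)c(O)c3)[C@H]2CO[Si](c4ccccc4)(c5ccccc5)C(C)(C)C)cc1O | intermediate
25 | (3-hydroxy-4-methoxyphenyl)[(3S,4R,5S)-5-(3-hydroxy-4-methoxyphenyl)-4-(hydroxymethyl)oxolan-3-yl]methanone | COc1ccc(C(=O)[C@@H]2CO[C@H](c3ccc(OC)c(O)c3)[C@H]2CO)cc1O | target

**Step count and risks**

Total steps: 15. Longest linear sequence: 15 steps (1 to 25); bromide 2 enters a second time in step 12.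

Steps most likely to fail:

1. Step 10. The benzylic cation may be diverted before the oxygen closes on it, through proton loss from C3 to a styrene, hydride shift, or bimolecular attack of product enol ether or a second aldehyde on the activated substrate, and closure may not be fully trans-selective. The fallback sets out from 15. Acid-catalysed homoconjugate addition of water (TsOH·H2O cat., THF–H2O, rt) would open the cyclopropane at the benzylic carbon with a large excess of an external oxygen nucleophile. The resulting γ-hydroxy aldehyde closes to the lactol (2S,3R)-2-Ar-3-[(tert-butyldiphenylsilyloxy)methyl]tetrahydrofuran-5-ol F1. Dehydration of F1 through its anomeric mesylate (MsCl, Et3N, CH2Cl2, 0 °C to reflux), the usual way from 2-deoxy lactols to cyclic enol ethers, would come back to the route at 16.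

2. Step 11. The 2-aryl enol ether may break down in the chloroiminium/HCl medium by protonation at C4 followed by hydrolysis or by ionisation at C2, and silyl groups may be lost. The fallback sets out from 16 and avoids electrophilic formylation. Br2 (CH2Cl2, −78 °C, where the enol ether reacts far faster than the arenes) would add across C4=C5 to give the (2S,3R)-2-Ar-4,5-dibromo-3-[(tert-butyldiphenylsilyloxy)methyl]tetrahydrofuran F2. Et3N would remove HBr to give the (2S,3R)-2-Ar-4-bromo-3-[(tert-butyldiphenylsilyloxy)methyl]-2,3-dihydrofuran F3. t-BuLi (2 equiv, THF, −78 °C) would exchange bromine for lithium to give the (2S,3R)-2-Ar-3-[(tert-butyldiphenylsilyloxy)methyl]-4-lithio-2,3-dihydrofuran F4. Quenching with DMF would come back to the route at 18.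

3. Step 14. Hydride may attack the ketone carbonyl (1,2) instead of C5, and the base equilibration may open the ring by β-elimination of O1 from the enolate. The fallback sets out from 21 and needs neither hydride nor base. Bu4NF/AcOH (THF, rt) would remove all three silyl groups to give the enone [(2S,3R)-2-(3-hydroxy-4-methoxyphenyl)-3-(hydroxymethyl)-2,3-dihydrofuran-4-yl](3-hydroxy-4-methoxyphenyl)methanone F5. Hydroxyl-directed hydrogenation with [Ir(cod)(PCy3)(py)]PF6 under H2 (CH2Cl2, rt) would then deliver hydrogen to C4=C5 from the face of the C3 hydroxymethyl group. That places the C4 hydrogen cis to CH2OH and the aroyl group trans, and comes back to the route at 25.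

Further compounds
F1 | step 10 | (2S,3R)-2-Ar-3-[(tert-butyldiphenylsilyloxy)methyl]tetrahydrofuran-5-ol (anomer mixture) | O1[C@H](c2ccc(OC)c(O[Si](C)(C)C(C)(C)C)c2)[C@@H](CO[Si](c2ccccc2)(c2ccccc2)C(C)(C)C)CC1O
F2 | step 11 | (2S,3R)-2-Ar-4,5-dibromo-3-[(tert-butyldiphenylsilyloxy)methyl]tetrahydrofuran | O1[C@H](c2ccc(OC)c(O[Si](C)(C)C(C)(C)C)c2)[C@@H](CO[Si](c2ccccc2)(c2ccccc2)C(C)(C)C)C(Br)C1Br
F3 | step 11 | (2S,3R)-2-Ar-4-bromo-3-[(tert-butyldiphenylsilyloxy)methyl]-2,3-dihydrofuran | O1[C@H](c2ccc(OC)c(O[Si](C)(C)C(C)(C)C)c2)[C@@H](CO[Si](c2ccccc2)(c2ccccc2)C(C)(C)C)C(Br)=C1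
F4 | step 11 | (2S,3R)-2-Ar-3-[(tert-butyldiphenylsilyloxy)methyl]-4-lithio-2,3-dihydrofuran | O1[C@H](c2ccc(OC)c(O[Si](C)(C)C(C)(C)C)c2)[C@@H](CO[Si](c2ccccc2)(c2ccccc2)C(C)(C)C)C([Li])=C1
F5 | step 14 | [(2S,3R)-2-(3-hydroxy-4-methoxyphenyl)-3-(hydroxymethyl)-2,3-dihydrofuran-4-yl](3-hydroxy-4-methoxyphenyl)methanone | O1[C@H](c2ccc(OC)c(O)c2)[C@@H](CO)C(C(=O)c2ccc(OC)c(O)c2)=C1
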